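**Plan**
- Retrosynthesis: remove the C8 tiglate and the C10/C13 acetates; C1=O/C10–O come from an (E)-C1=C10 olefin (syn-dihydroxylation, then oxidation), C14 from an enol triflate, C13 from lactone enolate + CH2O, and the cis-epoxide from an (E)-C4=C5 olefin (syn-diol, then closure with inversion at C5).
- What remains is a cyclodec-5-enone: the C10 carbonyl and the C4=C5 olefin are joined through C1–C2–C3, which is the oxy-Cope retron. Cutting C2–C3 and joining C5–C10 gives a cyclohexanol (ring C5–C10) with vinyl on C10 and isopropenyl on C5, trans-fused to the C6/C7 lactone.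
- Forward: Evans aldol (C6–C7) and lactonisation; Mukaiyama aldol (C8–C9); a carbonyl-ene reaction closes the cyclohexane through the helper bond C5–C10; vinyl addition; the anionic oxy-Cope then expands the six-membered ring to the ten-membered ring by forming C2–C3 and breaking C5–C10.
- Stereochemistry: C6/C7 from the auxiliary, C8 by Felkin addition, C11 by attack trans to C8 on the lactone enolate; C4, C5 and C10 by osmylation from the outer face of the macrocycle, with C5 inverted on epoxide closure.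

Key step: step 12

Remark: germacrane numbering is used for all compounds (C1 ketone carbon, C4/C5 epoxide, C6 lactone O-bearing carbon, C8 tiglate-bearing carbon, C10 acetoxy-bearing carbon, C11–C13 lactone carbons, C14/C15 methyls); α is the face of the C6, C8 and C10 oxygens.

Step 1
Reactants: 1 (S)-4-benzyloxazolidin-2-one; 2 methyl 4-chloro-4-oxobutanoate
Product: 3 (S)-4-benzyl-3-(4-methoxy-4-oxobutanoyl)oxazolidin-2-one
Conditions: n-BuLi, THF, −78 °C; then 2, −78 → 0 °C
Reagents that add atoms: none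
Why: N-acylation of the lithiated oxazolidinone by the acid chloride should be much faster than attack on the methyl ester, and no stereocentre is formed.

Step 2
Reactants: 3; 4 3-methylbut-2-enal
Product: 6 (S)-4-benzyl-3-[(2R,3S)-2-(2-methylprop-1-en-1-yl)-5-oxooxolane-3-carbonyl]oxazolidin-2-one, via syn-aldol adduct 5 (not isolated)
Conditions: Bu2BOTf, iPr2NEt, CH2Cl2, 0 °C; 4, −78 → 0 °C; pH 7 buffer, MeOH, H2O2; then PPTS (cat.), CH2Cl2, 23 °C
Reagents that add atoms: none
Why: Evans syn-aldol: soft enolisation is selective for the imide α-CH2, the boron Z-enolate reacts through a Zimmerman–Traxler chair in which the (S)-benzyl auxiliary sets C7 and C6 (syn), and the γ-hydroxy ester should then close to the trans-4,5-disubstituted butanolide.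

Step 3
Reactants: 6
Product: 7 S-ethyl (2R,3S)-2-(2-methylprop-1-en-1-yl)-5-oxooxolane-3-carbothioate
Conditions: EtSH, n-BuLi, THF, −78 → 0 °C; aq. NH4Cl
Reagents that add atoms: ethanethiol CCS
Why: Acyl transfer: the thiolate should attack the exocyclic imide carbonyl irreversibly (oxazolidinone anion leaves), whereas addition to the lactone is reversible; C6 and C7 are untouched.

Step 4
Reactants: 7
Product: 8 (2R,3S)-2-(2-methylprop-1-en-1-yl)-5-oxooxolane-3-carbaldehyde
Conditions: Et3SiH, 10% Pd/C, acetone, 23 °C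
Reagents that add atoms: none
Why: Fukuyama reduction of the thioester should stop at the aldehyde and spare the lactone and the trisubstituted olefin; the trans aldehyde is also the thermodynamic C7 epimer.

Step 5
Reactants: 9 S-ethyl ethanethioate
Product: 10 1-(ethylsulfanyl)-1-(trimethylsilyloxy)ethene
Conditions: LiN(iPr)2, THF, −78 °C; Me3SiCl
Reagents that add atoms: chlorotrimethylsilane C[Si](C)(C)Cl
Why: Kinetic enolisation of the thioester and O-silylation give the silyl ketene thioacetal needed for the Mukaiyama aldol.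

Step 6
Reactants: 8; 10
Product: 11 S-ethyl (3S)-3-hydroxy-3-[(2R,3R)-2-(2-methylprop-1-en-1-yl)-5-oxooxolan-3-yl]propanethioate
Conditions: BF3·OEt2, CH2Cl2, −78 °C; aq. NaHCO3
Reagents that add atoms: none
Why: Mukaiyama aldol through an open transition state: Felkin–Anh attack anti to the more substituted C7–C6 bond should set C8 as (S), with O8 syn to C11 along C6–C7–C8–C9.

Step 7
Reactants: 11
Product: 12 S-ethyl (3S)-3-[(tert-butyldimethylsilyl)oxy]-3-[(2R,3S)-2-(2-methylprop-1-en-1-yl)-5-oxooxolan-3-yl]propanethioate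
Conditions: TBSOTf, 2,6-lutidine, CH2Cl2, −78 → 0 °C
Reagents that add atoms: tert-butyldimethylsilyl triflate CC(C)(C)[Si](C)(C)OS(=O)(=O)C(F)(F)F
Why: Silylation gives a non-chelating C8 ether that prevents retro-aldol or elimination and remains in place until step 21.

Step 8
Reactants: 12
Product: 13 (3S)-3-[(tert-butyldimethylsilyl)oxy]-3-[(2R,3S)-2-(2-methylprop-1-en-1-yl)-5-oxooxolan-3-yl]propanal
Conditions: Et3SiH, 10% Pd/C, acetone, 23 °C
Reagents that add atoms: none
Why: A second Fukuyama reduction should deliver the C10 aldehyde chemoselectively in the presence of the lactone.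

Step 9
Reactants: 13
Product: 14 (3aS,4S,6R,7S,7aS)-4-[(tert-butyldimethylsilyl)oxy]-6-hydroxy-7-(prop-1-en-2-yl)hexahydro-1-benzofuran-2(3H)-one
Conditions: Me2AlCl, CH2Cl2, −78 → −40 °C; aq. potassium sodium tartrate
Reagents that add atoms: none
Why: Lewis-acid-promoted intramolecular carbonyl-ene reaction of the citronellal-to-isopulegol kind: the C10 aldehyde bonds to C5 of the 2-methylpropenyl group through a chair in which O8, the trans lactone fusion, the new isopropenyl group and O10 are all equatorial, which should set C5 trans to O6 and make the helper bond C5–C10.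

Step 10
Reactants: 14
Product: 15 (3aS,4S,7R,7aS)-4-[(tert-butyldimethylsilyl)oxy]-7-(prop-1-en-2-yl)tetrahydro-1-benzofuran-2,6(3H,7H)-dione
Conditions: Dess–Martin periodinane, NaHCO3, CH2Cl2, 0 → 23 °C
Reagents that add atoms: none
Why: Buffered Dess–Martin oxidation should give the C10 ketone without moving the β,γ-olefin into conjugation; the equatorial isopropenyl group is the stable C5 epimer.

Step 11
Reactants: 15
Product: 16 (3aS,4S,6R,7R,7aS)-4-[(tert-butyldimethylsilyl)oxy]-6-ethenyl-6-hydroxy-7-(prop-1-en-2-yl)hexahydro-1-benzofuran-2(3H)-one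
Conditions: CH2=CHMgBr, CeCl3, THF, −78 °C; aq. NH4Cl
Reagents that add atoms: vinylmagnesium bromide C=C[Mg]Br
Why: The weakly basic organocerium reagent should add to the ketone without enolisation or attack on the lactone, from the equatorial direction of the locked chair (axial approach meets the axial H6 and H8), giving vinyl equatorial and trans to isopropenyl with O10 axial.

Step 12
Reactants: 16
Product: 20 (4E)-8α-[(tert-butyldimethylsilyl)oxy]-10-[(triethylsilyl)oxy]-13,14-dinorgermacra-1(10),4-dien-12,6α-olide (C2 trans to C9 across C1=C10), via dipotassium alkoxide-enolate 17 (not isolated), via ring-expanded dipotassium bis-enolate 18 (not isolated), via bis-triethylsilyl derivative 19 (not isolated)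
Conditions: KN(SiMe3)2 (2.3 equiv), 18-crown-6, THF, −78 → 20 °C; then Et3SiCl, −78 °C; aq. NaHCO3
Reagents that add atoms: chlorotriethylsilane CC[Si](CC)(CC)Cl
Why: KN(SiMe3)2 removes the C10 hydroxyl proton and one lactone α-proton so that no proton source remains, and the potassium alkoxide should undergo a charge-accelerated [3,3]-sigmatropic shift in which the C5–C10 bond of the cyclohexane breaks as the vinyl terminus C2 bonds to the isopropenyl terminus C3; the closest known reaction type is the anionic oxy-Cope ring expansion of trans-1,2-dialkenylcyclohexanols to (E)-cyclodec-5-enones. The ten-membered carbocycle is closed by the C2–C3 bond through a six-membered chair transition state fused like a trans-decalin to the cyclohexane, that is a four-carbon ring expansion (6 → 10) and not an end-to-end macrocyclisation, and the trans-fused lactone is carried through unchanged. No new stereocentre is formed; the two new stereo-elements, the E geometry of C4=C5 and the enolate geometry at C1=C10 (C2 trans to C9), follow from C6 and C9 being equatorial on that chair, which the trans-diequatorial vinyl and isopropenyl groups of the locked bicycle enforce. The step needs chair-over-boat selectivity, a regio-defined C1=C10 enolate and an inert lactone: the first comes from the diequatorial geometry, the second from full deprotonation (without a proton shuttle the enolate cannot drift towards C9 and expel the C8 silyloxy group), and the third from holding the lactone as its enolate until both enolates are silylated. Aqueous work-up should hydrolyse only the ketene silyl acetal, returning the lactone and leaving the triethylsilyl enol ether of the C10 ketone. The chair also delivers the ring in the crown shape with O10 and C15 on the β-face, on which the later outer-face oxidations rely.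

Step 13
Reactants: 20
Product: 21 (4E)-8α-[(tert-butyldimethylsilyl)oxy]-10-[(trifluoromethanesulfonyl)oxy]-13,14-dinorgermacra-1(10),4-dien-12,6α-olide
Conditions: CsF, PhNTf2, DME, 23 °C
Reagents that add atoms: N-phenylbis(trifluoromethanesulfonimide) O=S(=O)(N(c1ccccc1)S(=O)(=O)C(F)(F)F)C(F)(F)F
Why: Fluoride cleaves the silyl enol ether and the caesium enolate is O-triflated in the same flask with retention of regiochemistry and olefin geometry, giving an enol triflate that is both the precursor of the C14 methyl olefin and a mask for C1=C10 towards osmylation.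

Step 14
Reactants: 21
Product: 22 8α-[(tert-butyldimethylsilyl)oxy]-4α,5β-dihydroxy-10-[(trifluoromethanesulfonyl)oxy]-13,14-dinorgermacr-1(10)-en-12,6α-olide
Conditions: OsO4 (5 mol %), N-methylmorpholine N-oxide, acetone/H2O, 0 → 23 °C
Reagents that add atoms: osmium tetroxide O=[Os](=O)(=O)=O; N-methylmorpholine N-oxide C[N+]1([O-])CCOCC1; water O
Why: Syn-dihydroxylation should take only the electron-rich C4=C5 olefin (the enol triflate is deactivated) and from the outer face of the crown conformer, anti to C7 with H6 eclipsing C15, the same face peracids use on E,E-germacra-1(10),4-dienolides, which sets C4 (O α) and gives O5 β.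

Step 15
Reactants: 22
Product: 24 8α-[(tert-butyldimethylsilyl)oxy]-4α,5α-epoxy-10-[(trifluoromethanesulfonyl)oxy]-13,14-dinorgermacr-1(10)-en-12,6α-olide, via C5 mesylate 23 (not isolated)
Conditions: MsCl, Et3N, CH2Cl2, −20 °C; then DBU, 23 °C
Reagents that add atoms: none
Why: Only the secondary C5 hydroxyl is sulfonylated, and intramolecular Williamson closure by the tertiary C4 alkoxide should invert C5, turning the syn-diol of the E-olefin into the cis-epoxide with C4 (R) and C5 (S).

Step 16
Reactants: 24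
Product: 25 (1(10)E)-8α-[(tert-butyldimethylsilyl)oxy]-4α,5α-epoxy-13-norgermacr-1(10)-en-12,6α-olide
Conditions: Me2Zn, Pd(PPh3)4 (5 mol %), THF, 50 °C; aq. NH4Cl
Reagents that add atoms: dimethylzinc C[Zn]C
Why: Negishi coupling (oxidative addition of the enol triflate to zerovalent palladium, methyl transfer from zinc, reductive elimination) should install C14 with retention of geometry, giving the 1(10)E olefin, and tolerates lactone and epoxide.

Step 17
Reactants: 25
Product: 27 13-acetoxy-8α-[(tert-butyldimethylsilyl)oxy]-4α,5α-epoxy-11βH-germacr-1(10)-en-12,6α-olide, via lithium alkoxide 26 (not isolated)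
Conditions: LiN(iPr)2, THF, −78 °C; CH2O (gas, from cracked paraformaldehyde), −78 → −40 °C; then Ac2O, −78 → 0 °C
Reagents that add atoms: formaldehyde C=O; acetic anhydride CC(=O)OC(C)=O
Why: Aldol reaction of the lactone enolate with formaldehyde should occur on the face of C11 opposite to C8 (C13 α, H11 β), and acetylating the lithium aldolate in the flask gives the acetate without exposing it to free base.

Step 18
Reactants: 27
Product: 28 13-acetoxy-8α-[(tert-butyldimethylsilyl)oxy]-4α,5α-epoxy-1β,10α-dihydroxy-11βH-germacran-12,6α-olide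
Conditions: OsO4 (5 mol %), N-methylmorpholine N-oxide, acetone/H2O, 23 °C
Reagents that add atoms: osmium tetroxide O=[Os](=O)(=O)=O; N-methylmorpholine N-oxide C[N+]1([O-])CCOCC1; water O
Why: Suprafacial dihydroxylation of the E-olefin from its outer face (C14 on the β-face, as in the 1β,10α-oxidation of germacranolides) should set C10 with O α and methyl β, the C1 hydroxyl being only a handle for the next step.

Step 19
Reactants: 28
Product: 29 13-acetoxy-8α-[(tert-butyldimethylsilyl)oxy]-4α,5α-epoxy-10α-hydroxy-1-oxo-11βH-germacran-12,6α-olide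
Conditions: Dess–Martin periodinane, NaHCO3, CH2Cl2, 0 → 23 °C
Reagents that add atoms: none
Why: Only the secondary C1 alcohol of the secondary/tertiary diol can be oxidised, giving the α-ketol under buffered, non-basic conditions that spare the epoxide and the β-acetoxy lactone.

Step 20
Reactants: 29
Product: 30 10α,13-diacetoxy-8α-[(tert-butyldimethylsilyl)oxy]-4α,5α-epoxy-1-oxo-11βH-germacran-12,6α-olide
Conditions: Ac2O, DMAP, pyridine, 40 °C
Reagents that add atoms: acetic anhydride CC(=O)OC(C)=O
Why: DMAP-catalysed acylation is the standard way to acetylate a tertiary α-ketol, and the weak base pyridine should not trigger elimination of the C13 acetate.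

Step 21
Reactants: 30
Product: 31 10α,13-diacetoxy-4α,5α-epoxy-8α-hydroxy-1-oxo-11βH-germacran-12,6α-olide
Conditions: HF·pyridine, pyridine, THF, 0 → 23 °C
Reagents that add atoms: none
Why: Buffered fluoride desilylation should free the C8 hydroxyl without opening the epoxide or cleaving the esters.

Step 22
Reactants: 31
Product: 32 (4R,5S,6S,7R,8S,10R,11R)-10,13-diacetoxy-4,5-epoxy-8-[(E)-2-methylbut-2-enoyloxy]-1-oxogermacran-12,6-olide (CNP0305680.1)
Conditions: (E)-2-methylbut-2-enoyl chloride, DMAP, pyridine, CH2Cl2, 0 → 23 °C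
Reagents that add atoms: (E)-2-methylbut-2-enoyl chloride C/C=C(\C)C(Cl)=O
Why: Acylation of the secondary C8 alcohol with the stable E (tigloyl) chloride under mild base completes the target with all stereocentres already in place.

**Compound list**
1 | (S)-4-benzyloxazolidin-2-one | O=C1OC[C@H](Cc2ccccc2)N1 | starting material
2 | methyl 4-chloro-4-oxobutanoate | COC(=O)CCC(Cl)=O | starting material
3 | (S)-4-benzyl-3-(4-methoxy-4-oxobutanoyl)oxazolidin-2-one | COC(=O)CCC(=O)N1[C@@H](Cc2ccccc2)COC1=O | intermediate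
4 | 3-methylbut-2-enal | CC(C)=CC=O | starting material
5 | methyl (3S,4R)-3-[(S)-4-benzyl-2-oxooxazolidine-3-carbonyl]-4-hydroxy-6-methylhept-5-enoate | COC(=O)C[C@@H]([C@H](O)C=C(C)C)C(=O)N1[C@@H](Cc2ccccc2)COC1=O | intermediate
6 | (S)-4-benzyl-3-[(2R,3S)-2-(2-methylprop-1-en-1-yl)-5-oxooxolane-3-carbonyl]oxazolidin-2-one | CC(C)=C[C@H]1OC(=O)C[C@@H]1C(=O)N1[C@@H](Cc2ccccc2)COC1=O | intermediate
7 | S-ethyl (2R,3S)-2-(2-methylprop-1-en-1-yl)-5-oxooxolane-3-carbothioate | CC(C)=C[C@H]1OC(=O)C[C@@H]1C(=O)SCC | intermediate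
8 | (2R,3S)-2-(2-methylprop-1-en-1-yl)-5-oxooxolane-3-carbaldehyde | CC(C)=C[C@H]1OC(=O)C[C@@H]1C=O | intermediate
9 | S-ethyl ethanethioate | CCSC(C)=O | starting material
10 | 1-(ethylsulfanyl)-1-(trimethylsilyloxy)ethene | C=C(SCC)O[Si](C)(C)C | intermediate
11 | S-ethyl (3S)-3-hydroxy-3-[(2R,3R)-2-(2-methylprop-1-en-1-yl)-5-oxooxolan-3-yl]propanethioate | CC(C)=C[C@H]1OC(=O)C[C@@H]1[C@@H](O)CC(=O)SCC | intermediate
12 | S-ethyl (3S)-3-[(tert-butyldimethylsilyl)oxy]-3-[(2R,3S)-2-(2-methylprop-1-en-1-yl)-5-oxooxolan-3-yl]propanethioate | CC(C)=C[C@H]1OC(=O)C[C@@H]1[C@@H](O[Si](C)(C)C(C)(C)C)CC(=O)SCC | intermediate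
13 | (3S)-3-[(tert-butyldimethylsilyl)oxy]-3-[(2R,3S)-2-(2-methylprop-1-en-1-yl)-5-oxooxolan-3-yl]propanal | CC(C)=C[C@H]1OC(=O)C[C@@H]1[C@@H](O[Si](C)(C)C(C)(C)C)CC=O | intermediate
14 | (3aS,4S,6R,7S,7aS)-4-[(tert-butyldimethylsilyl)oxy]-6-hydroxy-7-(prop-1-en-2-yl)hexahydro-1-benzofuran-2(3H)-one | C=C(C)[C@H]1[C@H](O)C[C@H](O[Si](C)(C)C(C)(C)C)[C@H]2CC(=O)O[C@H]12 | intermediate
15 | (3aS,4S,7R,7aS)-4-[(tert-butyldimethylsilyl)oxy]-7-(prop-1-en-2-yl)tetrahydro-1-benzofuran-2,6(3H,7H)-dione | C=C(C)[C@H]1C(=O)C[C@H](O[Si](C)(C)C(C)(C)C)[C@H]2CC(=O)O[C@H]12 | intermediate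
16 | (3aS,4S,6R,7R,7aS)-4-[(tert-butyldimethylsilyl)oxy]-6-ethenyl-6-hydroxy-7-(prop-1-en-2-yl)hexahydro-1-benzofuran-2(3H)-one | C=C(C)[C@H]1[C@](O)(C=C)C[C@H](O[Si](C)(C)C(C)(C)C)[C@H]2CC(=O)O[C@H]12 | intermediate
17 | dipotassium salt of 16 (C10 alkoxide and lactone enolate) | [K+].[K+].C=C(C)[C@H]1[C@]([O-])(C=C)C[C@H](O[Si](C)(C)C(C)(C)C)[C@H]2C=C([O-])O[C@H]12 | intermediate
18 | dipotassium bis-enolate of the ring-expanded keto lactone (C1=C10 enolate with C2 trans to C9, 4E olefin, lactone enolate) | [K+].[K+].[O-]/C1=C\CC/C(C)=C/[C@H]2OC([O-])=C[C@@H]2[C@@H](O[Si](C)(C)C(C)(C)C)C1 | intermediate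
19 | bis(triethylsilyl) derivative of 18 (C10 silyl enol ether and lactone ketene silyl acetal) | CC[Si](CC)(CC)O/C1=C\CC/C(C)=C/[C@H]2OC(O[Si](CC)(CC)CC)=C[C@@H]2[C@@H](O[Si](C)(C)C(C)(C)C)C1 | intermediate
20 | (4E)-8α-[(tert-butyldimethylsilyl)oxy]-10-[(triethylsilyl)oxy]-13,14-dinorgermacra-1(10),4-dien-12,6α-olide (C2 trans to C9, H7 α) | CC[Si](CC)(CC)O/C1=C\CC/C(C)=C/[C@H]2OC(=O)C[C@@H]2[C@@H](O[Si](C)(C)C(C)(C)C)C1 | intermediate
21 | (4E)-8α-[(tert-butyldimethylsilyl)oxy]-10-[(trifluoromethanesulfonyl)oxy]-13,14-dinorgermacra-1(10),4-dien-12,6α-olide | O=S(=O)(O/C1=C\CC/C(C)=C/[C@H]2OC(=O)C[C@@H]2[C@@H](O[Si](C)(C)C(C)(C)C)C1)C(F)(F)F | intermediate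
22 | 8α-[(tert-butyldimethylsilyl)oxy]-4α,5β-dihydroxy-10-[(trifluoromethanesulfonyl)oxy]-13,14-dinorgermacr-1(10)-en-12,6α-olide (4R,5R) | O=S(=O)(O/C1=C\CC[C@@](C)(O)[C@H](O)[C@H]2OC(=O)C[C@@H]2[C@@H](O[Si](C)(C)C(C)(C)C)C1)C(F)(F)F | intermediate
23 | 5β-methanesulfonate of 22 | O=S(=O)(O/C1=C\CC[C@@](C)(O)[C@H](OS(C)(=O)=O)[C@H]2OC(=O)C[C@@H]2[C@@H](O[Si](C)(C)C(C)(C)C)C1)C(F)(F)F | intermediate
24 | 8α-[(tert-butyldimethylsilyl)oxy]-4α,5α-epoxy-10-[(trifluoromethanesulfonyl)oxy]-13,14-dinorgermacr-1(10)-en-12,6α-olide (4R,5S) | O=S(=O)(O/C1=C\CC[C@@]2(C)O[C@H]2[C@H]2OC(=O)C[C@@H]2[C@@H](O[Si](C)(C)C(C)(C)C)C1)C(F)(F)F | intermediate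
25 | (1(10)E)-8α-[(tert-butyldimethylsilyl)oxy]-4α,5α-epoxy-13-norgermacr-1(10)-en-12,6α-olide | C/C1=C\CC[C@@]2(C)O[C@H]2[C@H]2OC(=O)C[C@@H]2[C@@H](O[Si](C)(C)C(C)(C)C)C1 | intermediate
26 | lithium alkoxide of (1(10)E)-8α-[(tert-butyldimethylsilyl)oxy]-4α,5α-epoxy-13-hydroxy-11βH-germacr-1(10)-en-12,6α-olide | [Li+].C/C1=C\CC[C@@]2(C)O[C@H]2[C@H]2OC(=O)[C@@H](C[O-])[C@@H]2[C@@H](O[Si](C)(C)C(C)(C)C)C1 | intermediate
27 | (1(10)E)-13-acetoxy-8α-[(tert-butyldimethylsilyl)oxy]-4α,5α-epoxy-11βH-germacr-1(10)-en-12,6α-olide | C/C1=C\CC[C@@]2(C)O[C@H]2[C@H]2OC(=O)[C@@H](COC(C)=O)[C@@H]2[C@@H](O[Si](C)(C)C(C)(C)C)C1 | intermediate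
28 | 13-acetoxy-8α-[(tert-butyldimethylsilyl)oxy]-4α,5α-epoxy-1β,10α-dihydroxy-11βH-germacran-12,6α-olide | C[C@]1(O)[C@H](O)CC[C@@]2(C)O[C@H]2[C@H]2OC(=O)[C@@H](COC(C)=O)[C@@H]2[C@@H](O[Si](C)(C)C(C)(C)C)C1 | intermediate
29 | 13-acetoxy-8α-[(tert-butyldimethylsilyl)oxy]-4α,5α-epoxy-10α-hydroxy-1-oxo-11βH-germacran-12,6α-olide | C[C@]1(O)C(=O)CC[C@@]2(C)O[C@H]2[C@H]2OC(=O)[C@@H](COC(C)=O)[C@@H]2[C@@H](O[Si](C)(C)C(C)(C)C)C1 | intermediate
30 | 10α,13-diacetoxy-8α-[(tert-butyldimethylsilyl)oxy]-4α,5α-epoxy-1-oxo-11βH-germacran-12,6α-olide | C[C@]1(OC(C)=O)C(=O)CC[C@@]2(C)O[C@H]2[C@H]2OC(=O)[C@@H](COC(C)=O)[C@@H]2[C@@H](O[Si](C)(C)C(C)(C)C)C1 | intermediate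
31 | 10α,13-diacetoxy-4α,5α-epoxy-8α-hydroxy-1-oxo-11βH-germacran-12,6α-olide | C[C@]1(OC(C)=O)C(=O)CC[C@@]2(C)O[C@H]2[C@H]2OC(=O)[C@@H](COC(C)=O)[C@@H]2[C@@H](O)C1 | intermediate
32 | (4R,5S,6S,7R,8S,10R,11R)-10,13-diacetoxy-4,5-epoxy-8-[(E)-2-methylbut-2-enoyloxy]-1-oxogermacran-12,6-olide (4α,5α-epoxide, 6α,12-olide, 8α-tiglate, 10α-acetate, 11βH) | C/C=C(\C)C(=O)O[C@H]1C[C@@](C)(OC(C)=O)C(=O)CC[C@@]2(C)O[C@H]2[C@H]2OC(=O)[C@@H](COC(C)=O)[C@@H]21 | target

Total steps: 22. Longest linear sequence: 21 (steps 1–4 and 6–22; step 5 prepares reagent 10).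

**Steps most likely to fail**

Step 12. The potassium lactone enolate may decompose at the temperature the rearrangement needs (ketene formation, acyl transfer to the C10 alkoxide). Partial proton exchange may also scramble the C1=C10 enolate and lead to β-elimination of the C8 silyloxy group. The fallback sets out from 16 and comes back at 21, bypassing step 13 as well. The lactone of 16 is reduced with i-Bu2AlH to the lactol F1, which MeOH/PPTS converts into the methyl acetal F2, leaving no acidic C–H. The oxy-Cope rearrangement is then run with KH/18-crown-6 (1.2 equiv) and the single enolate is trapped directly with PhNTf2 to give the enol triflate acetal F3. Mild hydrolysis (AcOH/THF/H2O) gives the enol triflate lactol F4, and oxidation with TEMPO/PhI(OAc)2 returns lactone 21.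

Step 18. Facial selectivity in the osmylation of C1=C10 may be poor, because the cis-epoxide changes the ring shape on which the outer-face argument rests. The fallback sets out from 27 and comes back at 28, replacing conformational control by delivery from the C8 hydroxyl. Desilylation of 27 (HF·pyridine) gives the homoallylic alcohol F5. Hydrogen-bond-directed dihydroxylation with stoichiometric OsO4·TMEDA (CH2Cl2, −78 °C, then aq. NaHSO3) places O10 syn to O8 (α) and, being suprafacial on the E-olefin, O1 β, giving the triol F6. Selective silylation of the less hindered C8 hydroxyl (TBSCl, imidazole, DMF, 0 °C) returns 28.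

Step 6. Diastereoselection at C8 may be low, since the α-stereocentre is part of a ring and the lactone oxygen may oppose the Felkin preference. The fallback sets out from 8 and comes back at 11, replacing substrate control by reagent control. The tin enolate of (R)-3-acetyl-4-isopropylthiazolidine-2-thione (Sn(OTf)2, N-ethylpiperidine, CH2Cl2, −78 °C), reacting through its chelated transition state, adds to 8 to give the thiazolidinethione aldol adduct F7. Transthioesterification with EtSH/K2CO3 then gives thioester 11 and releases the auxiliary.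

Further compounds
F1 | step 12 | lactol from i-Bu2AlH reduction of 16 (C12 hemiacetal, both anomers) | C=C(C)[C@H]1[C@](O)(C=C)C[C@H](O[Si](C)(C)C(C)(C)C)[C@H]2CC(O)O[C@H]12
F2 | step 12 | methyl acetal of F1 | C=C(C)[C@H]1[C@](O)(C=C)C[C@H](O[Si](C)(C)C(C)(C)C)[C@H]2CC(OC)O[C@H]12
F3 | step 12 | ring-expanded C10 enol triflate with the lactone masked as its methyl acetal | O=S(=O)(O/C1=C\CC/C(C)=C/[C@H]2OC(OC)C[C@@H]2[C@@H](O[Si](C)(C)C(C)(C)C)C1)C(F)(F)F
F4 | step 12 | ring-expanded C10 enol triflate lactol | O=S(=O)(O/C1=C\CC/C(C)=C/[C@H]2OC(O)C[C@@H]2[C@@H](O[Si](C)(C)C(C)(C)C)C1)C(F)(F)F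
F5 | step 18 | (1(10)E)-13-acetoxy-4α,5α-epoxy-8α-hydroxy-11βH-germacr-1(10)-en-12,6α-olide | C/C1=C\CC[C@@]2(C)O[C@H]2[C@H]2OC(=O)[C@@H](COC(C)=O)[C@@H]2[C@@H](O)C1
F6 | step 18 | 13-acetoxy-4α,5α-epoxy-1β,8α,10α-trihydroxy-11βH-germacran-12,6α-olide | C[C@]1(O)[C@H](O)CC[C@@]2(C)O[C@H]2[C@H]2OC(=O)[C@@H](COC(C)=O)[C@@H]2[C@@H](O)C1
F7 | step 6 | (S)-3-hydroxy-3-[(2R,3R)-2-(2-methylprop-1-en-1-yl)-5-oxooxolan-3-yl]-1-[(R)-4-isopropyl-2-thioxothiazolidin-3-yl]propan-1-one | CC(C)=C[C@H]1OC(=O)C[C@@H]1[C@@H](O)CC(=O)N1[C@H](C(C)C)CSC1=S
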